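**Strategy.** The route rests on cutting both aryl–C(OH) bonds: C-1–C-7 of ring A (the free-phenol ring) and C-1′–C-7′ of ring B (the O-benzylated ring), where C-7 and C-7′ are the benzylic carbinol carbons. These two carbons carry the same OH, CH3 and 4-methylpentyl groups, so one enantiopure 6-methylheptan-2-yl benzoate can serve twice. In one operation, two α-lithiated (S)-benzoates are captured by an achiral bis(aryl boronic ester), both aryl groups shift from boron to carbon as benzoate leaves, and oxidation reveals both (S)-carbinols; no ring is formed. The precursor is the SEM/TBS-protected benzyl aryl ether carrying a neopentyl glycol boronate at C-1 and C-1′, each ortho to oxygen.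

Key step: step 9

Remarks on the chemistry:
- The target is (7S,7′S). Hydrogen is replaced by aryl with the C–O position kept, so the (S)-benzoate is the required antipode.
- Boron carries neopentyl glycol (Bneop) and not pinacol: the hindered α-lithiated secondary dialkyl benzoate adds slowly and reversibly to pinacol esters.
- The phenol is masked as a SEM acetal, so that fluoride alone unmasks both oxygens in one final step and the acid-sensitive tertiary benzylic carbinols never meet acid.
- Assumption: a Prelog-type ketoreductase from a commercial panel accepts 6-methylheptan-2-one.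
- Abbreviations: SEM = 2-(trimethylsilyl)ethoxymethyl; TBS = tert-butyldimethylsilyl; Bneop = 5,5-dimethyl-1,3,2-dioxaborinan-2-yl; TIB = 2,4,6-triisopropylbenzoyl; CPME = cyclopentyl methyl ether.

**Route**

Step 1
Reactants: 1 6-methylheptan-2-one
Product: 2 (S)-6-methylheptan-2-ol
Conditions: (S)-selective ketoreductase (Prelog-type), NADP+ (cat.), iPrOH, phosphate buffer pH 7, 30 °C
Reagents that add atoms: none
Why: Enzymatic carbonyl reduction with Prelog selectivity, in which the enzyme pocket directs NADPH hydride to the re face of the methyl ketone and should set the (S) centre, while isopropanol regenerates the cofactor.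

Step 2
Reactants: 2 (S)-6-methylheptan-2-ol; 3 2,4,6-triisopropylbenzoyl chloride
Product: 5 (S)-6-methylheptan-2-yl 2,4,6-triisopropylbenzoate, via sodium alkoxide 4 (not isolated)
Conditions: NaH, THF, 0 °C → rt; then 3, 60 °C
Reagents that add atoms: none
Why: O-acylation of the alkoxide by the hindered aroyl chloride (addition–elimination) leaves the stereogenic C–O bond untouched, so the (S) configuration is carried over.

Step 3
Reactants: 6 methyl 4-bromo-3-hydroxybenzoate
Product: 7 methyl 4-bromo-3-{[2-(trimethylsilyl)ethoxy]methoxy}benzoate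
Conditions: SEMCl, iPr2NEt, CH2Cl2, 0 °C → rt
Reagents that add atoms: 2-(trimethylsilyl)ethoxymethyl chloride (SEMCl), C[Si](C)(C)CCOCCl
Why: O-alkylation of the acidic ortho-bromophenol by an α-chloro ether is a standard acetal protection that the ester and aryl bromide tolerate.

Step 4
Reactants: 7 methyl 4-bromo-3-{[2-(trimethylsilyl)ethoxy]methoxy}benzoate
Product: 8 (4-bromo-3-{[2-(trimethylsilyl)ethoxy]methoxy}phenyl)methanol
Conditions: DIBAL-H (2.5 equiv), CH2Cl2, −78 → 0 °C; aq. Rochelle salt
Reagents that add atoms: none
Why: DIBAL-H reduces the ester to the primary alcohol at low temperature, where the aryl bromide and the SEM acetal are inert.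

Step 5
Reactants: 8 (4-bromo-3-{[2-(trimethylsilyl)ethoxy]methoxy}phenyl)methanol; 6 methyl 4-bromo-3-hydroxybenzoate
Product: 9 methyl 4-bromo-3-[(4-bromo-3-{[2-(trimethylsilyl)ethoxy]methoxy}benzyl)oxy]benzoate
Conditions: PPh3, DIAD, THF, 0 °C → rt
Reagents that add atoms: none
Why: Mitsunobu etherification, in which the acidic phenol protonates the betaine and its phenoxide displaces the primary benzylic oxyphosphonium by SN2 to form the aryl benzyl ether directly.

Step 6
Reactants: 9 methyl 4-bromo-3-[(4-bromo-3-{[2-(trimethylsilyl)ethoxy]methoxy}benzyl)oxy]benzoate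
Product: 10 {4-bromo-3-[(4-bromo-3-{[2-(trimethylsilyl)ethoxy]methoxy}benzyl)oxy]phenyl}methanol
Conditions: DIBAL-H (2.5 equiv), CH2Cl2, −78 → 0 °C; aq. Rochelle salt
Reagents that add atoms: none
Why: DIBAL-H ester reduction as in step 4; the aryl benzyl ether, both aryl bromides and the SEM acetal do not react with the hydride.

Step 7
Reactants: 10 {4-bromo-3-[(4-bromo-3-{[2-(trimethylsilyl)ethoxy]methoxy}benzyl)oxy]phenyl}methanol
Product: 11 TBS ether of 10 (the dibromide)
Conditions: TBSCl, imidazole, DMF, rt
Reagents that add atoms: tert-butyldimethylsilyl chloride (TBSCl), CC(C)(C)[Si](C)(C)Cl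
Why: Imidazole-promoted silylation of the only free hydroxyl, a primary benzylic alcohol, removes the last acidic proton before organolithium chemistry.

Step 8
Reactants: 11 TBS ether of 10 (the dibromide); 12 bis(neopentyl glycolato)diboron
Product: 13 bis(neopentyl glycol boronate), both Br of 11 replaced by Bneop
Conditions: 12 (2.6 equiv), PdCl2(dppf) (6 mol %), KOAc, 1,4-dioxane, 85 °C
Reagents that add atoms: none
Why: Twofold Miyaura borylation (oxidative addition into each C–Br, acetate-assisted transmetalation from the diboron, reductive elimination), for which the small neopentyl glycol diboron suits ortho-alkoxy aryl bromides.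

Step 9
Reactants: 5 (S)-6-methylheptan-2-yl 2,4,6-triisopropylbenzoate; 13 bis(neopentyl glycol boronate)
Product: 17 SEM/TBS-protected disydonol A, via lithiated benzoate 14 (not isolated), via bis-boronate ate complex 15 (not isolated), via bis(tertiary boronic ester) 16 (not isolated)
Conditions: 5 (3.0 equiv), sBuLi (2.8 equiv), TMEDA, CPME, −60 °C; then 13 (1.0 equiv), −60 °C → rt → 45 °C; then 2 M NaOH, 30% H2O2, THF, 0 °C → rt
Reagents that add atoms: hydrogen peroxide, OO
Why: sBuLi/TMEDA removes the carbinol C–H of 5 with retention to give the configurationally stable α-oxy organolithium 14, which adds to each trigonal boron of 13 with retention; in each ate unit of 15 the aryl group then shifts from boron to carbon anti to the departing triisopropylbenzoate (inversion at carbon), and peroxide oxidation of 16 replaces boron by hydroxyl with retention. The closest known reaction type is the lithiation–borylation of secondary dialkyl 2,4,6-triisopropylbenzoates with neopentyl glycol boronic esters to tertiary boronic esters and tertiary alcohols, here run at two boron atoms of one substrate. No ring is closed. Both new stereocentres are controlled only by the carbinol configuration of 5 (stereospecific transfer): the net change is H replaced by aryl with the C–O position kept, so (S)-5 should give (S) at C-7 and at C-7′. The step needs stereospecificity and chemoselectivity for boron over the benzylic ether CH2; these are secured by the low-temperature configurational stability of the hindered carbanion, by the unhindered neopentyl glycol esters that favour fast ate formation, and by keeping 5 in excess over sBuLi so that no free alkyllithium meets 13. The electron-rich ortho-alkoxyaryl groups are good migrating groups, so the shift should be complete on warming.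

Step 10
Reactants: 17 SEM/TBS-protected disydonol A
Product: 19 disydonol A, via SEM-protected disydonol A 18 (not isolated)
Conditions: TBAF (excess), THF, rt; then DMPU, 65 °C; aq. work-up
Reagents that add atoms: none
Why: Fluoride desilylation cleaves the TBS ether at room temperature and, on heating, attacks the SEM silicon to trigger fragmentation to ethylene, formaldehyde and phenoxide, all without acid, so the tertiary benzylic carbinols should not ionise.

**Compound list**

1 | 6-methylheptan-2-one | CC(C)CCCC(C)=O | starting material
2 | (S)-6-methylheptan-2-ol | CC(C)CCC[C@H](C)O | intermediate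
3 | 2,4,6-triisopropylbenzoyl chloride | CC(C)c1cc(C(C)C)c(C(Cl)=O)c(C(C)C)c1 | starting material
4 | sodium (S)-6-methylheptan-2-olate (not isolated) | CC(C)CCC[C@H](C)[O-].[Na+] | intermediate
5 | (S)-6-methylheptan-2-yl 2,4,6-triisopropylbenzoate | CC(C)CCC[C@H](C)OC(=O)c1c(C(C)C)cc(C(C)C)cc1C(C)C | intermediate
6 | methyl 4-bromo-3-hydroxybenzoate | COC(=O)c1ccc(Br)c(O)c1 | starting material
7 | methyl 4-bromo-3-{[2-(trimethylsilyl)ethoxy]methoxy}benzoate | COC(=O)c1ccc(Br)c(OCOCC[Si](C)(C)C)c1 | intermediate
8 | (4-bromo-3-{[2-(trimethylsilyl)ethoxy]methoxy}phenyl)methanol | OCc1ccc(Br)c(OCOCC[Si](C)(C)C)c1 | intermediate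
9 | methyl 4-bromo-3-[(4-bromo-3-{[2-(trimethylsilyl)ethoxy]methoxy}benzyl)oxy]benzoate | COC(=O)c1ccc(Br)c(OCc2ccc(Br)c(OCOCC[Si](C)(C)C)c2)c1 | intermediate
10 | {4-bromo-3-[(4-bromo-3-{[2-(trimethylsilyl)ethoxy]methoxy}benzyl)oxy]phenyl}methanol | OCc1ccc(Br)c(OCc2ccc(Br)c(OCOCC[Si](C)(C)C)c2)c1 | intermediate
11 | TBS ether of 10 (dibromide): 4-bromo-3-[(4-bromo-3-SEM-oxybenzyl)oxy]benzyl tert-butyldimethylsilyl ether | C[Si](C)(C)CCOCOc1cc(COc2cc(CO[Si](C)(C)C(C)(C)C)ccc2Br)ccc1Br | intermediate
12 | bis(neopentyl glycolato)diboron [5,5,5′,5′-tetramethyl-2,2′-bi(1,3,2-dioxaborinane)] | CC1(C)COB(OC1)B1OCC(C)(C)CO1 | starting material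
13 | bis(neopentyl glycol boronate): 11 with each Br replaced by 5,5-dimethyl-1,3,2-dioxaborinan-2-yl (achiral) | C[Si](C)(C)CCOCOc1cc(COc2cc(CO[Si](C)(C)C(C)(C)C)ccc2B2OCC(C)(C)CO2)ccc1B1OCC(C)(C)CO1 | intermediate
14 | (S)-2-lithio-6-methylheptan-2-yl 2,4,6-triisopropylbenzoate (not isolated) | CC(C)CCC[C@]([Li])(C)OC(=O)c1c(C(C)C)cc(C(C)C)cc1C(C)C | intermediate
15 | dilithium bis-boronate ate complex: each boron of 13 bonded to the (S)-configured benzoate-bearing carbon (not isolated) | [Li+].[Li+].CC(C)CCC[C@](C)(OC(=O)c1c(C(C)C)cc(C(C)C)cc1C(C)C)[B-]1(OCC(C)(C)CO1)c1ccc(COc2cc(CO[Si](C)(C)C(C)(C)C)ccc2[B-]2(OCC(C)(C)CO2)[C@@](C)(OC(=O)c2c(C(C)C)cc(C(C)C)cc2C(C)C)CCCC(C)C)cc1OCOCC[Si](C)(C)C | intermediate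
16 | bis(tertiary benzylic neopentyl glycol boronic ester), (R,R) by CIP, Bneop in the place of each future OH (not isolated) | CC(C)CCC[C@](C)(B1OCC(C)(C)CO1)c1ccc(COc2cc(CO[Si](C)(C)C(C)(C)C)ccc2[C@@](C)(B2OCC(C)(C)CO2)CCCC(C)C)cc1OCOCC[Si](C)(C)C | intermediate
17 | SEM/TBS-protected disydonol A, (S,S) | CC(C)CCC[C@](C)(O)c1ccc(COc2cc(CO[Si](C)(C)C(C)(C)C)ccc2[C@@](C)(O)CCCC(C)C)cc1OCOCC[Si](C)(C)C | intermediate
18 | SEM-protected disydonol A, (S,S), primary alcohol free (not isolated in the main route) | CC(C)CCC[C@](C)(O)c1ccc(COc2cc(CO)ccc2[C@@](C)(O)CCCC(C)C)cc1OCOCC[Si](C)(C)C | intermediate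
19 | disydonol A, (7S,7′S) | CC(C)CCC[C@](C)(O)c1ccc(COc2cc(CO)ccc2[C@@](C)(O)CCCC(C)C)cc1O | target

**Count**

Total steps: 10. Longest linear sequence: 8 steps (steps 3–10 from 6); the benzoate branch (steps 1–2) joins at step 9.

**Steps most likely to fail**

1. Step 9. Ate-complex formation at the two ortho-alkoxy-flanked boron atoms may be slow or reversible, so that the carbanion is lost before the aryl shift; the reaction would then stall after one addition and lose stereochemical fidelity. The fallback reverses the roles of the partners, making the aryl-bearing carbon the carbanion and the alkyl group the migrating group, which is the best-established variant of this chemistry. It sets out from dibromide 11. Double bromine–lithium exchange (nBuLi, THF, −78 °C) and acylation with N-methoxy-N-methylacetamide would give the bis(methyl ketone) F1. Asymmetric transfer hydrogenation (RuCl[(R,R)-TsDPEN](p-cymene), HCO2H/Et3N) should give the (R,R)-bis(1-arylethanol) F2. Carbamoylation (iPr2NCOCl, Et3N, toluene, reflux) would give the bis(N,N-diisopropylcarbamate) F3. Benzylic lithiation of F3 (sBuLi, Et2O, −78 °C), addition of 4-methylpentylboronic acid pinacol ester, MgBr2/MeOH-assisted 1,2-alkyl shift and NaOH/H2O2 oxidation would come back to the route at 17. The same retention–retention–inversion–retention course applies, so the (R)-carbamates should give the (S)-carbinols.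

2. Step 8. Hydrodebromination may overtake the second C–B bond formation, and the neopentyl glycol esters may hydrolyse in part during purification. The fallback replaces palladium catalysis by halogen–metal exchange. It sets out from 11: double bromine–lithium exchange (nBuLi, THF, −78 °C), quench with B(OiPr)3 and mild aqueous work-up would give the bis(boronic acid) F4, which is condensed with neopentyl glycol (MgSO4, CH2Cl2, rt) and comes back to the route at 13.

3. Step 10. Fragmentation of the phenolic SEM acetal under fluoride may be incomplete, or the released formaldehyde may be recaptured by the electron-rich phenoxide ring. The fallback separates the two deprotections and removes the acetal by Lewis-acid activation of its oxygen. It sets out from 17: TBAF in THF at 0 °C → rt with isolation of 18, then TMSOTf/2,2′-bipyridyl in CH2Cl2 at 0 °C followed by water (transient trimethylsilyl ethers hydrolyse on work-up), arriving at 19.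

**Further compounds**

F1 | step 9 | bis(methyl ketone): 11 with each Br replaced by acetyl | CC(=O)c1ccc(COc2cc(CO[Si](C)(C)C(C)(C)C)ccc2C(C)=O)cc1OCOCC[Si](C)(C)C
F2 | step 9 | (R,R)-bis(1-hydroxyethyl) compound | C[C@@H](O)c1ccc(COc2cc(CO[Si](C)(C)C(C)(C)C)ccc2[C@@H](C)O)cc1OCOCC[Si](C)(C)C
F3 | step 9 | (R,R)-bis(N,N-diisopropylcarbamate) of F2 | C[C@@H](OC(=O)N(C(C)C)C(C)C)c1ccc(COc2cc(CO[Si](C)(C)C(C)(C)C)ccc2[C@@H](C)OC(=O)N(C(C)C)C(C)C)cc1OCOCC[Si](C)(C)C
F4 | step 8 | bis(boronic acid): 11 with each Br replaced by B(OH)2 | OB(O)c1ccc(COc2cc(CO[Si](C)(C)C(C)(C)C)ccc2B(O)O)cc1OCOCC[Si](C)(C)C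
F0 | step 10 | none | none
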